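**Retrosynthetic overview**

1. The target comes from hydrogenolysis of its 7,4'-dibenzyl ether, which comes from O5 methylation after O7 benzylation of a ring A 5,7-diol; O5–H is hydrogen-bonded to the C4 carbonyl and reacts last.
2. Ring A (C4a–C5–C6–C7–C8–C8a) is opened at C5–C6 by a Claisen disconnection. The plan rests on the 1,3 (resorcinol) relation of the oxygens on C5 and C7, with methoxy on C6 and C8: C5 and C7 are former carbonyl carbons, and C6 and C8 arrive already methoxylated in methoxyacetyl-derived units.
3. The keto ester for this closure comes from lateral methoxyacetylation of a 2-(methoxymethyl)-4-pyranone-3-carboxylate that already carries ring B.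
4. The pyranone comes from C-acylation of methyl 4-methoxyacetoacetate with a 3-aryl-3-chloro-2-methoxyacryloyl chloride and O-cyclization; the acid comes from chloroformylation and oxidation of 4-(benzyloxy)phenyl methoxymethyl ketone.
5. Ring order: ring B is bought, ring C (the pyranone) is closed in step 4, ring A is closed last in step 6.

Key step: step 6

Assumption: the chloroalkenes 4, 5, 6, 8 and 9 are carried as E/Z mixtures (SMILES without alkene descriptors), because the ring closure of step 4 should convert both isomers into the same pyranone.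

**Route**

Step 1
Reactants: 1 4-(benzyloxy)phenylmagnesium bromide; 2 N,2-dimethoxy-N-methylacetamide
Product: 3 1-[4-(benzyloxy)phenyl]-2-methoxyethan-1-one
Conditions: THF, 0 °C → rt; then 1 M HCl
Reagents that add atoms: none
Why: Weinreb ketone synthesis, in which the N-methoxy-N-methylamide should accept only one equivalent of the aryl Grignard reagent and release the ketone on acidic work-up.

Step 2
Reactants: 3 1-[4-(benzyloxy)phenyl]-2-methoxyethan-1-one
Product: 5 3-[4-(benzyloxy)phenyl]-3-chloro-2-methoxyprop-2-enal, via chlorovinyl iminium chloride 4 (not isolated)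
Conditions: POCl3, DMF, 0 → 60 °C; then H2O, 0 °C → rt
Reagents that add atoms: N,N-dimethylformamide CN(C)C=O; phosphoryl chloride O=P(Cl)(Cl)Cl; water O
Why: Vilsmeier–Haack chloroformylation of an enolizable aryl ketone, in which the enol is formylated at the methoxy-bearing carbon, the ketone oxygen is exchanged for chlorine, and hydrolysis of iminium salt 4 should liberate the aldehyde.

Step 3
Reactants: 5 3-[4-(benzyloxy)phenyl]-3-chloro-2-methoxyprop-2-enal
Product: 6 3-[4-(benzyloxy)phenyl]-3-chloro-2-methoxyprop-2-enoic acid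
Conditions: NaClO2, NaH2PO4, 2-methyl-2-butene, t-BuOH/H2O, rt
Reagents that add atoms: sodium chlorite [Na+].[O-]Cl=O
Why: Pinnick oxidation, which should convert the enal into the acid without touching the vinyl chloride, the enol ether or the benzyl ether, the alkene additive removing hypochlorous acid.

Step 4
Reactants: 6 3-[4-(benzyloxy)phenyl]-3-chloro-2-methoxyprop-2-enoic acid; 7 methyl 4-methoxy-3-oxobutanoate
Product: 10 methyl 6-[4-(benzyloxy)phenyl]-5-methoxy-2-(methoxymethyl)-4-oxo-4H-pyran-3-carboxylate, via acid chloride 8 (not isolated), via acyclic triketo ester 9 (not isolated)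
Conditions: (COCl)2, cat. DMF, CH2Cl2, 0 °C → rt, evaporate; then 7, MgCl2, Et3N, MeCN, 0 °C → rt, then 60 °C
Reagents that add atoms: none
Why: C-acylation of the magnesium enolate of a β-keto ester by an acid chloride, followed by intramolecular addition–elimination of the methoxyacetyl enol oxygen at the chlorine-bearing carbon (6-endo O-cyclization, the oxygen counterpart of the quinolone and chromone syntheses from ortho-halo aroyl chlorides), should give the 4-pyranone from either alkene isomer.

Step 5
Reactants: 10 methyl 6-[4-(benzyloxy)phenyl]-5-methoxy-2-(methoxymethyl)-4-oxo-4H-pyran-3-carboxylate; 2 N,2-dimethoxy-N-methylacetamide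
Product: 11 methyl 6-[4-(benzyloxy)phenyl]-2-(1,3-dimethoxy-2-oxopropyl)-5-methoxy-4-oxo-4H-pyran-3-carboxylate
Conditions: LiN(SiMe3)2 (1.2 equiv), THF, −78 °C; then 2, −78 → −40 °C; then AcOH, −78 °C
Reagents that add atoms: none
Why: Lateral (vinylogous) deprotonation of the 2-methoxymethyl group of a 4-pyranone and acylation of the extended enolate by a Weinreb amide should stop at the ketone; the new stereocentre is enolizable, is formed racemic and is removed in step 6.

Step 6
Reactants: 11 methyl 6-[4-(benzyloxy)phenyl]-2-(1,3-dimethoxy-2-oxopropyl)-5-methoxy-4-oxo-4H-pyran-3-carboxylate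
Product: 13 2-[4-(benzyloxy)phenyl]-5,7-dihydroxy-3,6,8-trimethoxy-4H-chromen-4-one, via cyclic 5-keto tautomer 12 (not isolated)
Conditions: LiN(iPr)2 (3.3 equiv), THF, −78 → 0 °C; then 1 M HCl
Reagents that add atoms: none
Why: Proposed new method: LiN(iPr)2 should first remove the doubly activated C8–H and then a proton of the terminal C6 methylene, and the C6 carbanion of this dianion adds to the ester carbonyl on the pyranone (the future C5) and expels methoxide, an intramolecular Claisen (Dieckmann-type) condensation whose closest known relatives are the base-mediated cyclization of methyl 2-(2-oxoalkyl)benzoates to naphthalene-1,3-diols and the biomimetic aromatization of polyketo esters, a 4-pyranone-3-carboxylate not having served as the ester carrier. Ring A closes by a 6-(enolendo)-exo-trig attack through a six-membered transition structure, the enolate bond between C8 and C8a being free to take the geometry that places C6 next to the ester. The trione 12 so formed is deprotonated at C6 by the expelled methoxide and should appear after acidification as the aromatic 5,7-diol, which makes the closure irreversible. No stereocentre is formed, and the racemic C8 centre of 11 becomes sp2. The step needs carbon attack from C6 in preference to attack by the enolate oxygen on C7 (enol lactone) or by C8: the last-formed C6 carbanion is the most nucleophilic site of the dianion, C8 could close only a four-membered ring, the pyranone C4 carbonyl cannot be reached by the three-atom chain, and a hindered amide base should leave the ester and the pyranone untouched while the oxygen pathway stays reversible.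

Step 7
Reactants: 13 2-[4-(benzyloxy)phenyl]-5,7-dihydroxy-3,6,8-trimethoxy-4H-chromen-4-one
Product: 14 7-(benzyloxy)-2-[4-(benzyloxy)phenyl]-5-hydroxy-3,6,8-trimethoxy-4H-chromen-4-one
Conditions: BnBr (1.05 equiv), K2CO3 (1.1 equiv), DMF, rt
Reagents that add atoms: benzyl bromide BrCc1ccccc1
Why: Williamson ether synthesis at the more acidic 7-hydroxyl, the 5-hydroxyl being held in a hydrogen bond to the C4 carbonyl and therefore expected to stay free with one equivalent of halide under mild carbonate conditions.

Step 8
Reactants: 14 7-(benzyloxy)-2-[4-(benzyloxy)phenyl]-5-hydroxy-3,6,8-trimethoxy-4H-chromen-4-one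
Product: 15 7-(benzyloxy)-2-[4-(benzyloxy)phenyl]-3,5,6,8-tetramethoxy-4H-chromen-4-one
Conditions: Me2SO4 (excess), K2CO3, acetone, reflux
Reagents that add atoms: dimethyl sulfate COS(=O)(=O)OC
Why: Williamson-type O-methylation of the chelated 5-hydroxyl under forcing conditions, the usual way to etherify a 5-hydroxyflavone once no other hydroxyl is free.

Step 9
Reactants: 15 7-(benzyloxy)-2-[4-(benzyloxy)phenyl]-3,5,6,8-tetramethoxy-4H-chromen-4-one
Product: 16 7-hydroxy-2-(4-hydroxyphenyl)-3,5,6,8-tetramethoxy-4H-chromen-4-one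
Conditions: H2 (1 atm), 10% Pd/C, EtOAc/MeOH, rt
Reagents that add atoms: none
Why: Catalytic hydrogenolysis of both benzyl aryl ethers, under which the tetrasubstituted C2–C3 double bond of the chromone and the methyl ethers should be inert.

**Compound list**

1 | 4-(benzyloxy)phenylmagnesium bromide | Br[Mg]c1ccc(OCc2ccccc2)cc1 | starting material
2 | N,2-dimethoxy-N-methylacetamide | COCC(=O)N(C)OC | starting material
3 | 1-[4-(benzyloxy)phenyl]-2-methoxyethan-1-one | COCC(=O)c1ccc(OCc2ccccc2)cc1 | intermediate
4 | N-{3-[4-(benzyloxy)phenyl]-3-chloro-2-methoxyprop-2-en-1-ylidene}-N-methylmethanaminium chloride (E/Z mixture, counter-ion written as chloride) | C[N+](C)=CC(OC)=C(Cl)c1ccc(OCc2ccccc2)cc1.[Cl-] | intermediate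
5 | 3-[4-(benzyloxy)phenyl]-3-chloro-2-methoxyprop-2-enal (E/Z mixture) | COC(C=O)=C(Cl)c1ccc(OCc2ccccc2)cc1 | intermediate
6 | 3-[4-(benzyloxy)phenyl]-3-chloro-2-methoxyprop-2-enoic acid (E/Z mixture) | COC(C(=O)O)=C(Cl)c1ccc(OCc2ccccc2)cc1 | intermediate
7 | methyl 4-methoxy-3-oxobutanoate | COCC(=O)CC(=O)OC | starting material
8 | 3-[4-(benzyloxy)phenyl]-3-chloro-2-methoxyprop-2-enoyl chloride (E/Z mixture) | COC(C(=O)Cl)=C(Cl)c1ccc(OCc2ccccc2)cc1 | intermediate
9 | methyl 2-{3-[4-(benzyloxy)phenyl]-3-chloro-2-methoxyprop-2-enoyl}-4-methoxy-3-oxobutanoate (E/Z mixture, enolized) | COCC(=O)C(C(=O)OC)C(=O)C(OC)=C(Cl)c1ccc(OCc2ccccc2)cc1 | intermediate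
10 | methyl 6-[4-(benzyloxy)phenyl]-5-methoxy-2-(methoxymethyl)-4-oxo-4H-pyran-3-carboxylate | COCc1oc(-c2ccc(OCc3ccccc3)cc2)c(OC)c(=O)c1C(=O)OC | intermediate
11 | methyl 6-[4-(benzyloxy)phenyl]-2-(1,3-dimethoxy-2-oxopropyl)-5-methoxy-4-oxo-4H-pyran-3-carboxylate (racemic, enolizable) | COCC(=O)C(OC)c1oc(-c2ccc(OCc3ccccc3)cc2)c(OC)c(=O)c1C(=O)OC | intermediate
12 | 2-[4-(benzyloxy)phenyl]-7-hydroxy-3,6,8-trimethoxy-4H-chromene-4,5(6H)-dione (racemic, present as its lithium enolate) | COC1C(=O)c2c(oc(-c3ccc(OCc4ccccc4)cc3)c(OC)c2=O)C(OC)=C1O | intermediate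
13 | 2-[4-(benzyloxy)phenyl]-5,7-dihydroxy-3,6,8-trimethoxy-4H-chromen-4-one | COc1c(O)c(OC)c2oc(-c3ccc(OCc4ccccc4)cc3)c(OC)c(=O)c2c1O | intermediate
14 | 7-(benzyloxy)-2-[4-(benzyloxy)phenyl]-5-hydroxy-3,6,8-trimethoxy-4H-chromen-4-one | COc1c(OCc2ccccc2)c(OC)c2oc(-c3ccc(OCc4ccccc4)cc3)c(OC)c(=O)c2c1O | intermediate
15 | 7-(benzyloxy)-2-[4-(benzyloxy)phenyl]-3,5,6,8-tetramethoxy-4H-chromen-4-one | COc1c(OCc2ccccc2)c(OC)c2oc(-c3ccc(OCc4ccccc4)cc3)c(OC)c(=O)c2c1OC | intermediate
16 | 7-hydroxy-2-(4-hydroxyphenyl)-3,5,6,8-tetramethoxy-4H-chromen-4-one | COc1c(O)c(OC)c2oc(-c3ccc(O)cc3)c(OC)c(=O)c2c1OC | target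

**Step count**

Total steps: 9. Longest linear sequence: 9 steps (1 → 16).

**Steps most likely to fail**

Step 6 (proposed new method). The ketone enolate oxygen may acylate in place of C6 and give an enol lactone, the second deprotonation may stay incomplete so that only the unreactive C8 monoanion is present, or the base may open the pyranone. The fallback takes ring A from phloroglucinol by known chemistry; it sets out from 3 and comes back at 13. Ketone 3 is carbomethoxylated (NaH, dimethyl carbonate, toluene, reflux) to methyl 3-[4-(benzyloxy)phenyl]-2-methoxy-3-oxopropanoate F1. Thermal condensation of F1 with benzene-1,3,5-triol (neat, about 240 °C, Mentzer pyrone synthesis) should give 2-[4-(benzyloxy)phenyl]-5,7-dihydroxy-3-methoxy-4H-chromen-4-one F2. N-Bromosuccinimide (2 equiv, DMF, 0 °C) should brominate the phloroglucinol ring to 2-[4-(benzyloxy)phenyl]-6,8-dibromo-5,7-dihydroxy-3-methoxy-4H-chromen-4-one F3. Copper-mediated methanolysis (NaOMe, CuBr, DMF/MeOH, reflux) then replaces both bromines by methoxy and gives 13.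

Step 5. The stabilized lateral anion may add too slowly to the amide, or the tetrahedral adduct may close onto the neighbouring ester before the quench. The fallback builds the side chain before the pyranone; it sets out from 7 and comes back at 11. The 1,3-dianion of 7 (NaH, then n-BuLi, THF, 0 °C) is acylated at its terminal carbon with amide 2 to give methyl 4,6-dimethoxy-3,5-dioxohexanoate F4. The 2,4-dianion of F4 (LiN(iPr)2, 2 equiv, THF, −78 °C) is acylated at C2, its last-formed carbanion, with acid chloride 8 to give methyl 2-{3-[4-(benzyloxy)phenyl]-3-chloro-2-methoxyprop-2-enoyl}-4,6-dimethoxy-3,5-dioxohexanoate F5. Warming F5 with Et3N closes the pyranone as in step 4 and gives 11.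

Step 4. The magnesium enolate may acylate on oxygen, the triacylmethane may lose its methoxyacetyl group by retro-Claisen cleavage, or the ring may close through the ester oxygen. The fallback closes the ring oxygen by dehydration of a 1,3,5-triketone; it sets out from 7 and comes back at 10. The 1,3-dianion of 7 (NaH, then n-BuLi, THF, 0 °C) is acylated with commercial methyl 4-(benzyloxy)benzoate to give methyl 5-[4-(benzyloxy)phenyl]-4-methoxy-3,5-dioxopentanoate F6. The 2,4-dianion of F6 (LiN(iPr)2, 2 equiv, THF, −78 °C) is acylated at C2 with methoxyacetyl chloride to give methyl 5-[4-(benzyloxy)phenyl]-4-methoxy-2-(methoxyacetyl)-3,5-dioxopentanoate F7. Acid-catalysed cyclodehydration of F7 (p-TsOH, toluene, 60 °C) should give 10.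

**Further compounds**

F1 | step 6 | methyl 3-[4-(benzyloxy)phenyl]-2-methoxy-3-oxopropanoate | COC(=O)C(OC)C(=O)c1ccc(OCc2ccccc2)cc1
F2 | step 6 | 2-[4-(benzyloxy)phenyl]-5,7-dihydroxy-3-methoxy-4H-chromen-4-one | COc1c(-c2ccc(OCc3ccccc3)cc2)oc2cc(O)cc(O)c2c1=O
F3 | step 6 | 2-[4-(benzyloxy)phenyl]-6,8-dibromo-5,7-dihydroxy-3-methoxy-4H-chromen-4-one | COc1c(-c2ccc(OCc3ccccc3)cc2)oc2c(Br)c(O)c(Br)c(O)c2c1=O
F4 | step 5 | methyl 4,6-dimethoxy-3,5-dioxohexanoate | COCC(=O)C(OC)C(=O)CC(=O)OC
F5 | step 5 | methyl 2-{3-[4-(benzyloxy)phenyl]-3-chloro-2-methoxyprop-2-enoyl}-4,6-dimethoxy-3,5-dioxohexanoate | COCC(=O)C(OC)C(=O)C(C(=O)OC)C(=O)C(OC)=C(Cl)c1ccc(OCc2ccccc2)cc1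
F6 | step 4 | methyl 5-[4-(benzyloxy)phenyl]-4-methoxy-3,5-dioxopentanoate | COC(=O)CC(=O)C(OC)C(=O)c1ccc(OCc2ccccc2)cc1
F7 | step 4 | methyl 5-[4-(benzyloxy)phenyl]-4-methoxy-2-(methoxyacetyl)-3,5-dioxopentanoate | COCC(=O)C(C(=O)OC)C(=O)C(OC)C(=O)c1ccc(OCc2ccccc2)cc1
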